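The unit here is the charge of L: L, G and J all count as fractions of it, so this flask starts with L at its full charge and G at 1.20 of that charge.

| setting | north-east | south | flask |
|---|---|---|---|
| L | 0.050 M | 0.050 M | 0.050 M |
| G | 1.2 equiv | 0.80 equiv | 1.20 equiv |
| remark | the very flask that is asked about, followed so far | run made earlier |  |
| time |  |  | 3.0 d |

| run | time / h | J / % |
|---|---|---|
| north-east | 2.50 | 17.5 |
| north-east | 6.00 | 19.1 |
| north-east | 12.0 | 19.5 |
| north-east | 20.0 | 20.5 |
| north-east | 25.0 | 20.9 |
| north-east | 30.0 | 22.1 |
| north-east | 40.0 | 20.8 |
| south | 0.500 | 5.4 |
| south | 1.00 | 9.8 |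
| south | 1.33 | 12.3 |
| south | 2.00 | 11.6 |
| south | 2.50 | 12.5 |
| south | 3.00 | 13.3 |

(standard deviation of a reading: 0.5 percentage points)

- what is added takes up no volume worth counting
- the analysis behind the earlier runs scatters by 0.5 percentage points, standard deviation
- a reading or a percentage of J counts all its forms, free or not

- beta: change nothing and wait 40 h more
- alpha: at 3.0 d add G, 100 % of the amount charged, then wait 40 h
- eta: at 3.0 d add L, 50.0 % of the amount charged, then wait 40 h

1. J, in percent of the L first charged, at 3.0 d
2. what to do for the largest gain in J; "none" if nothing gains more than 2 percentage points (beta / alpha / eta / none)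
3. J present, in percent of the L first charged, after alpha
4. J present, in percent of the L first charged, after eta

In the first instants the south run shows the fast part, with J at 5.4 % after 0.500 h and 9.8 % after 1.00 h. In the middle, the north-east flask, which is this flask, already reads 17.5 % at 2.50 h, and the climb has become a creep: from 19.1 % at 6.00 h, it reaches a mean of 21.1 % over the readings from 20.0 h on, a rise of 2 percentage points against a scatter of 0.5 points.

At the end I treat that top as a balance and divide the J by the product of the charge not in J and the G not in J, which gives 0.270. This ratio, the plateau number, is the equilibrium constant of that assumed balance times the charge of L, and it is what to watch in the readings. The last south reading gives 0.230, which is lower, but the south readings are still climbing, from 11.6 % at 2.00 h to 13.3 % at 3.00 h, so I keep the north-east number.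

Holding it and solving the balance again, I commit to 21.1 % now, 35.6 % after alpha and 29.5 % after eta, so alpha leads.

The forecast gives 22.5 % (21 % to 24 %), 37 % (32 % to 42 %) after alpha and 30 % (24 % to 33 %) after eta. Each of these stands above my figure, it also chooses alpha, and it says: “If G were dying, adding L would do nothing, but adding G would still win”.

This flask stands at 21.1 %, and alpha gives 35.6 % and eta 29.4 %, gains of 14 points and 8.3 points against 0.0054 points for beta.

    L → Z (k = 1.30 h⁻¹)
    L ⇌ X (K = 3.10, k = 0.380 h⁻¹)
    G + Z ⇌ J (K = 5.40 L mol⁻¹, k = 14.0 L mol⁻¹ h⁻¹)
    L + J ⇌ D, settled at all times (K = 36.0 L mol⁻¹)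

At 72.0 h free L in this flask is 0 %, X holds 0.0298 % and Z holds 78.9 %, so nearly all of the charge not in J is Z. With G at 82.4 % of its own charge, the plateau number on these amounts comes to 0.270. Carried to the neighbour flask with 4.80 equiv of G, 0.270 gives 53.5 %, and that neighbour stands at 53.5 %.

The readings are simulated with made-up constants; noise was put on by code.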